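Do not carry a yield from one charge to another unchecked.

| flask | substrate | time |
|---|---|---|
| Monday's | 1.00 M |  |
| Thursday's | 0.500 M |  |
| Wednesday's | 0.150 M | 14 h |

| run | time / h | [target] / M |
|---|---|---|
| Monday's run | 0.56 | 0.078 |
| Monday's run | 0.96 | 0.116 |
| Monday's run | 1.6 | 0.193 |
| Monday's run | 2.8 | 0.302 |
| Monday's run | 4.8 | 0.437 |
| Monday's run | 8.2 | 0.521 |
| Monday's run | 14 | 0.599 |
| Thursday's run | 0.56 | 0.037 |
| Thursday's run | 0.96 | 0.065 |
| Thursday's run | 1.6 | 0.112 |
| Thursday's run | 2.8 | 0.176 |
| Thursday's run | 4.8 | 0.242 |
| Thursday's run | 8.2 | 0.332 |
| Thursday's run | 14 | 0.352 |

(scatter of a reading: 0.01 M)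

* the exponent of [substrate] in the starting rate at the charge of the Monday's run (at the point where two percent of the substrate have become target) (one fixed amount of target, the same in the runs compared)
* target in the Wednesday's run at 14 h, as a share of the substrate charged

- Overall: substrate -> target.
- Constant volume, constant temperature.
- An order is taken over about fifteen percent of the charge, up and down.

Work with what is left over. Let u be the share of the charge that is not target at 14 h: 40.1% in Monday's run and 29.6% in Thursday's.

Now turn the question round. If each step is first-order, u at a fixed time does not depend on the charge, so the two readings should match. They differ by 10 percentage points, and the scatter of that difference is 2.2 points, so the gap is more than scatter.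

Measure the distance from that first-order case with the logarithm of the ratio of the two u values over the logarithm of the ratio of the charges. This reads 0.438; call it n, the charge exponent of the leftover share, which is zero in the first-order case.

Hold n constant down to Wednesday's charge, which is my own assumption. Then u there is 17.5%, and the yield is 82.5%. For the order, the target readings at 0.96 h give a rough 0.836.

The forecast says 80% for the yield, lower than my figure, and 0.87 for the order; it extrapolates to Wednesday's charge and arrives at “roughly 78–84% yield”.

The simulation gives 87.5% for Wednesday's run and 0.88 for the order, from these steps: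

    substrate ⇌ intermediate (0.5724 h⁻¹, 0.2826 h⁻¹)
    intermediate → target (0.3560 h⁻¹)
    substrate → target (0.1224 h⁻¹)
    2 substrate → homo dimer (0.4176 M⁻¹ h⁻¹)

At the start, substrate goes to homo dimer at 0.835 h⁻¹ per unit of substrate in Monday's run and at 0.125 h⁻¹ in Wednesday's, against 0.695 h⁻¹ by its two first-order exits. Wednesday's leftover share is 12.5%, so n between Thursday's and Wednesday's charges reads 0.717, steeper than the 0.438 between Monday's and Thursday's.

The numbers in the tables are calculated on assumed constants; scatter was added.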